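Some X does not become Q. That was the first item at the meeting, which had these flasks and questions before it.

| setting | south-west | south | east | north-west | south-east |
|---|---|---|---|---|---|
| G | 100 mM | 50.0 mM | 100 mM | 100 mM | 25.0 mM |
| X | 80.0 mM | 30.0 mM | 80.0 mM | 120 mM | 80.0 mM |
| E | 0.500 mM | 0.500 mM | 0.250 mM | 0.500 mM | 0.500 mM |
| time |  |  |  |  | 17 min |

| run | time / min | [Q] / mM |
|---|---|---|
| south-west run | 2.8 | 33.7 |
| south-west run | 5.7 | 49.1 |
| south-west run | 8.5 | 55.6 |
| south-west run | 11 | 59.6 |
| south-west run | 14 | 61.3 |
| south-west run | 17 | 61.9 |
| south run | 2.8 | 11.0 |
| south run | 5.7 | 16.9 |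
| south run | 8.5 | 19.3 |
| south run | 11 | 20.7 |
| south run | 14 | 21.5 |
| south run | 17 | 21.7 |
| east run | 2.8 | 19.7 |
| east run | 5.7 | 31.4 |
| east run | 8.5 | 38.7 |
| east run | 11 | 42.6 |
| east run | 14 | 46.1 |
| east run | 17 | 47.3 |
| north-west run | 2.8 | 46.3 |
| north-west run | 5.7 | 66.8 |
| north-west run | 8.5 | 76.0 |
| north-west run | 11 | 80.8 |
| north-west run | 14 | 83.7 |
| north-west run | 17 | 85.4 |

(readings scatter by 0.3 mM)

- Overall: G + X -> Q, with E as catalyst.
- Constant volume, constant temperature.
- Readings of a species count what is bound in complexes too.
- An order is taken over about fifteen percent of the charge, up and down.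

- the exponent of [X] in the starting rate at the charge of the south-west run (at the point where two percent of the G have become Q)
- the exponent of [E] in the starting rate at the charge of the south-west run (at the point where two percent of the G have become Q)
- the south run starts with 50.0 mM less of G and of X than the south-west run, and with no Q. Compared where both hold the same amount of G, once fifteen percent of what the south run was charged with has turned into Q, is the south run faster, slower or alike (within a tenth)?
- Q in the south-east run at 17 min, as a share of the G charged

The first speaker took the south-west run. At its last reading Q stood at 61.9 mM, which is 18.1 mM less than the X charged, while 38.1 mM of G had not become Q. She proposed to reckon with what is left and not with what is made. Measured against that last reading, the Q still to come in the south-west run fell from 28.2 mM to 12.8 mM between the first two readings, so she read the X there as disappearing at 0.272 min⁻¹. Of the X charged in that run, 77.4 % had appeared as Q by the last reading. The rest of that constant, 0.0616 min⁻¹, she named the loss constant of X: the fraction of the X present that disappears each minute without giving Q.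

The second speaker turned to the south-east run, where G is the limiting reagent, with 25.0 mM against 80.0 mM of X. With the loss constant, the X of that flask acts over 17 min as if it stood at its full charge for 10.5 min; the X spent on making Q is not counted in this.

I kept the minutes and add my own reckoning. In the south run, the fraction of G left gives 0.0887 min⁻¹ over the first reading, at a mean [X] of about 22.4 mM. Taking this constant as proportional to [X], and scaling it to the [X] charged in the south-east run, I get 0.317 min⁻¹. Over the time just found, my estimate for the south-east run is 3.55 % of the G left and 96.5 % of it turned into Q.

The forecaster gave 0.8 (0.6 to 1) for the exponent of [X] and 1 (0.85 to 1.1) for that of [E], and called the south run faster. For the south-east share the forecast was 93 % (82 % to 99 %), on the ground that “G should be mostly consumed”. My share is higher than the forecast's and lies inside its range.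

    E + G ⇌ EG (2112 M⁻¹ min⁻¹, 83.40 min⁻¹)
    EG + X → Q + E (786.0 M⁻¹ min⁻¹)
    X → Jo (0.05136 min⁻¹)
    EG → Vo + G (0.04764 min⁻¹)

Q in the south-east run at 17 min comes to 98.3 % of the G charged; the exponents at the south-west charge are 0.85 in [X] and 1.0 in [E], and at equal G the south run is faster. The step of EG into Vo + G makes no difference to that share. In the east run, with E at 0.250 mM, the X-to-Q constant scales to 0.105 min⁻¹; with 0.0616 min⁻¹ beside it, this gives 47.5 mM of Q at 17 min, against a reading of 47.3 mM.

The earlier runs and the new flask come from a simulation with constants of no real substance.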